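## Structural features

The target is a (2S)-flavanone: a benzene ring A is fused through C4a and C8a to a dihydropyranone ring C (O1, C2, C3, C4=O), and C2 carries a 4-hydroxyphenyl ring B. Ring A is fully substituted, with O1 on C8a, a prenyl group on C8, a methoxy group on C7, a second prenyl group on C6 and a hydroxyl on C5 that is hydrogen-bonded to the C4 carbonyl. C2 is the only stereocentre and has no stereogenic neighbour, so its configuration has to come from a catalyst, a reagent or a purchased building block. C2 is also the fragile point, because a flavanone opens to the 2'-hydroxychalcone by base-induced β-elimination of O1, and a free 4'-phenoxide makes this easier. The prenyl alkenes cyclise onto a neighbouring free phenol in strong acid, are saturated by hydrogenation and are attacked by electrophilic oxidants, so benzyl ethers, strongly acid-labile groups and harsh oxidations are excluded. The real difficulty is therefore the combination of a hexasubstituted ring A, an isolated benzylic C–O stereocentre and an end game that must stay close to neutral. The key step exploits three facts: O1–C8a–C4a–C4 is an ortho-quinone methide at the oxidation level of a salicylaldehyde, C2–C3 with ring B is a styrene, and the ring A aldehyde has two equivalent hydroxyls flanking the formyl group, so either one can become O1 while the other becomes the C5 oxygen.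

## Logic of the disconnections

**14 to 13.** The two O–Si bonds at the C5 and C4' oxygens are the last bonds to be cleaved. Both phenols carry the same silyl group so that one operation frees them, and a silyl ether is the one common phenol mask that leaves under neutral, non-reducing conditions. The gain is that no phenol is free during the acid and oxidation steps before it. The demand is a fluoride source buffered so that no phenoxide persists next to the ring C ketone.

**13 to 12 to 11.** No skeletal bond is cut here. The C4 ketone of 13 is taken back to the C4 alcohol 12 and this to the C4 methyl ether 11, because the ring-forming step delivers C4 as an ether, one oxidation level below the ketone. The gain is that the configuration at C4 no longer matters. The forward steps must exchange methoxy for hydroxyl at a very easily ionised benzylic carbon without elimination towards C3, and must oxidise a benzylic alcohol in the presence of two trisubstituted alkenes.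

**11 to 5, 7 and 8 (key disconnection).** O1–C2 and C3–C4 are cut, which opens ring C and removes both stereocentres. This is the retron of a hetero-Diels–Alder reaction between the alkene of 7 and an ortho-quinone methide that 5 and 8 generate. The gain is the largest in the route: a hexasubstituted salicylaldehyde, a simple styrene and an orthoester replace the whole chromane. Three design points follow.
- The phenol oxygen of 7 is a silyl ether and not an ester. An acyloxy group shares its lone pair with the carbonyl and would leave the styrene no better a π-nucleophile than the prenyl alkenes of 5, whereas a silyloxy group is a true para donor. An ester would also need base for its removal at the flavanone stage.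
- The second ortho oxygen of 5 is silylated, so only one quinone methide can form.
- A C4 epimer of 11 is equally useful only if it has the same C2 configuration. The forward step therefore needs control of the styrene π-face, not of the diastereomer ratio.

**7 to 6.** The C=C bond is cut to an aldehyde and a one-carbon ylide (Wittig). This places the silyl ether on a stable, purchasable aldehyde instead of a polymerisable vinylphenol. The demand is only that the base is consumed before the aryl silyl ether sees it.

**5 to 4 to 3.** One O–Si bond and then the O–CH3 bond at the para oxygen are cut. In 4 the two ortho hydroxyls are equivalent, and after the first silylation the remaining one is chelated and hindered, which should stop the reaction at the monosilyl stage. In 3 the para hydroxyl is the most acidic and the only one not chelated, which directs methylation. The demand is stoichiometric control in both steps.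

**3 to 1 and 2.** The two aryl–CH2 bonds at C3 and C5 of the aldehyde are cut, so that 1 takes up two equivalents of 2. The phloroglucinol anion is a vinylogous enolate that is alkylated on carbon, and its only two free ring positions are the required ones. The gain is a one-step entry from two commodity chemicals. The demand is to limit O-alkylation and a second alkylation at an already substituted carbon.

## Other disconnections considered

Alternative 1: The cut is at the two aryl–CH2 bonds of the prenyl groups (C6–C1'' and C8–C1''). This leaves the 6,8-diiodoflavanone A2 and the prenyl tin reagent A3. A double Stille coupling under a zerovalent palladium catalyst with a bulky trialkylphosphine would give A1, and removal of the 4'-acetate would give the target.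
- In its favour: ring C and C2 need not be built. A2 should be reachable in about three steps (7-O-methylation, 4'-O-acetylation, double iodination) from (2S)-naringenin A4 of the chiral pool. The coupling is neutral, which suits a flavanone, and the prenyl groups arrive last and never meet acid.
- Against it: each C–I bond lies between two oxygen-bearing carbons, so transmetalation is hindered and has to succeed twice. An allylic stannane can transfer through either terminus, so 1,1-dimethylallyl isomers and protodeiodination are the expected side paths. The free chelated 5-hydroxyl and stoichiometric tin are further burdens. The configuration at C2 is only as good as the purchased A4 and must survive a basic methylation and the final ester cleavage, both of which invite retro-oxa-Michael opening.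
- Comparison: structurally it adds two C–C bonds to a bought skeleton, where the chosen plan forms ring C and C2 together. Mechanistically its key step is a known reaction type, which is an advantage over a cycloaddition that is new, although its α-against-γ question has no counterpart in the chosen plan. In step economy it is the better plan (about five steps against eight). The chosen plan is preferred because C2 is set by a catalyst and no base is used once the flavanone exists.

Alternative 2: The cut runs through ring A. C8–C8a and C6–C7 are disconnected (C4a–C8a is broken and re-formed in the cascade) to the cyclobutenone A6 and the methoxyalkyne A7. On heating, A6 would open to a vinylketene, this would add the ynol ether in a [2+2] sense, and the new cyclobutenone would open again and close by 6π electrocyclisation to the phenol A5.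
- In its favour: every substituent of ring A is placed by the connectivity of the two partners. The three oxygens emerge already differentiated (free hydroxyl for O1, silyl ether at C5, methyl ether at C7). In this regiochemical respect it is better than steps 1 to 3 of the chosen plan, which rely on selectivity among similar hydroxyls. The cascade is a well-understood pericyclic sequence and is more predictable than a new asymmetric cycloaddition.
- Against it: A5 holds neither C4 nor ring C nor the stereocentre. C4a must still be acylated between two oxygen-bearing carbons. C2 must still be set, for example by an enantioselective closure of a 2'-hydroxychalcone, which is not dependable for so hindered and electron-rich a substrate. A6 and A7 each need several steps.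
- Comparison: structurally it solves ring A, which the chosen plan solves more cheaply though less elegantly, and leaves the stereocentre open. Mechanistically it is the safer key step. In step economy it is clearly longer (an estimated twelve steps or more).

Alternative 3: The cut is at O1–C8a and C4–C4a. Fluoride would unmask the aryne from the silyl triflate A9. The alkoxide of the hydroxy ester A10 would add at C8a, and the C4a aryl anion would attack the ester to close ring C and give A8. Removal of the two methoxymethyl groups would follow.
- In its favour: it is convergent. The ketone arrives at the correct oxidation level, so the two redox-adjusting steps of the chosen plan are unnecessary, a point on which it is better. C2 comes with A10, whose configuration can be set by well-established asymmetric ketone reduction and whose C–O bond is never broken. That is more certain than the catalyst control the chosen plan needs.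
- Against it: A9 is a hexasubstituted arene carrying prenyl, silyl and triflate groups in a fixed order, and its preparation would be long. Attack at C8a relies on the inductive pull of the C5 alkoxy group overriding the steric shield of the C8 prenyl group. A secondary benzylic alkoxide is a slow aryne nucleophile. Under basic fluoride a β-hydroxy ester can undergo retro-aldol cleavage or dehydration, the prenyl alkenes are possible ene partners of the aryne, and the new flavanone may open at C2. Acidic removal of the acetals risks cyclisation of prenyl onto phenol.
- Comparison: structurally it forms the same ring as the chosen plan by two different bonds and is its equal in convergence. Mechanistically it is better on the origin of C2 and worse on regiocontrol and base sensitivity. In step economy it is longer because of A9.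

Key step: step 5

Remark 1: the sense of induction of the chiral acid cannot be predicted with confidence; the catalyst enantiomer that leads into the (2S) series is chosen by a trial run.

Remark 2: ring positions are numbered as in the flavanone (O1, C2, C3, C4, C4a, C5 to C8, C8a; ring B primed) for 9 to 14 and for the atoms of 5 that become them.

## Route

Step 1
Reactants: 1 2,4,6-trihydroxybenzaldehyde; 2 prenyl bromide (1-bromo-3-methylbut-2-ene)
Product: 3 2,4,6-trihydroxy-3,5-bis(3-methylbut-2-enyl)benzaldehyde
Conditions: KOH (10% aq., 2.2 equiv), 2 (2.1 equiv, slow addition), 0 °C to rt
Reagents that add atoms: prenyl bromide (second equivalent of 2), CC(C)=CCBr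
Why: Base-mediated nuclear prenylation of an acylphloroglucinol, carried out twice in one flask; the phenolate is a vinylogous enolate that is alkylated on carbon in water, where the oxygens are solvated. The only two free ring carbons are the required ones, and each takes up one equivalent of 2.

Step 2
Reactants: 3 2,4,6-trihydroxy-3,5-bis(3-methylbut-2-enyl)benzaldehyde
Product: 4 2,6-dihydroxy-4-methoxy-3,5-bis(3-methylbut-2-enyl)benzaldehyde
Conditions: Me2SO4 (1.0 equiv), K2CO3 (1.0 equiv), acetone, 0 °C to rt
Reagents that add atoms: dimethyl sulfate, COS(=O)(=O)OC
Why: Selective O-methylation (Williamson type) of the para hydroxyl, which is the most acidic and the only one not chelated to the formyl group; a hard methylating agent favours oxygen over carbon.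

Step 3
Reactants: 4 2,6-dihydroxy-4-methoxy-3,5-bis(3-methylbut-2-enyl)benzaldehyde
Product: 5 2-(tert-butyldimethylsilyloxy)-6-hydroxy-4-methoxy-3,5-bis(3-methylbut-2-enyl)benzaldehyde
Conditions: TBSCl (1.1 equiv), imidazole (2.2 equiv), DMF, 0 °C to rt
Reagents that add atoms: tert-butyldimethylsilyl chloride, CC(C)(C)[Si](C)(C)Cl
Why: Phenol silylation; the two hydroxyls are equivalent, and after the first silylation the remaining one is locked in a hydrogen bond to the aldehyde and flanked by a prenyl group, so the second silylation should be much slower.

Step 4
Reactants: 6 4-(tert-butyldimethylsilyloxy)benzaldehyde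
Product: 7 tert-butyldimethyl(4-vinylphenoxy)silane [4-(tert-butyldimethylsilyloxy)styrene]
Conditions: Ph3PCH3Br (1.2 equiv), KOtBu (1.15 equiv), THF, 0 °C to rt
Reagents that add atoms: methyltriphenylphosphonium bromide, C[P+](c1ccccc1)(c1ccccc1)c1ccccc1.[Br-]
Why: Wittig methylenation of an aromatic aldehyde; the base is used in deficit relative to the phosphonium salt so that the aryl silyl ether meets only the ylide.

Step 5
Reactants: 5 2-(tert-butyldimethylsilyloxy)-6-hydroxy-4-methoxy-3,5-bis(3-methylbut-2-enyl)benzaldehyde; 7 tert-butyldimethyl(4-vinylphenoxy)silane; 8 trimethyl orthoformate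
Product: 11 (2S,4S)-5-(tert-butyldimethylsilyloxy)-2-[4-(tert-butyldimethylsilyloxy)phenyl]-4,7-dimethoxy-6,8-bis(3-methylbut-2-enyl)chroman, via dimethyl acetal 9 (not isolated), via 4-methoxy ortho-quinone methide 10 (not isolated)
Conditions: 3,3'-bis(2,4,6-triisopropylphenyl)-BINOL N-triflylphosphoramide (10 mol%, of the handedness that gives 11), 8 (1.5 equiv), 7 (2 equiv), 5 Å MS, toluene, −40 °C
Reagents that add atoms: none
Why: Proposed new method: the acid converts 5 and 8 into acetal 9 and then, by loss of methanol, into the protonated 4-methoxy ortho-quinone methide 10, an electron-poor 1-oxadiene (O1=C8a–C4a=C4) that stays hydrogen-bonded and ion-paired to the chiral phosphoramide anion through O1–H. The alkene of 7 attacks C4 with its CH2 terminus (C3–C4 bond) and O1 then closes on the developing benzylic cation (O1–C2 bond), so ring C is closed as a six-membered ring by an asynchronous inverse-electron-demand hetero-Diels–Alder [4+2] cycloaddition. The closest known reaction types are the chiral Brønsted acid catalysed [4+2] cycloaddition of ortho-quinone methides from ortho-hydroxybenzyl alcohols with styrenes and the achiral acid-promoted chroman synthesis from salicylaldehydes, orthoformates and alkenes; the new element is their combination on an aldehyde-derived alkoxy quinone methide. C2 is created in the O1–C2 closure next to the anion bound at O1–H, so the 3,3'-aryl groups of the catalyst should decide which π-face of the styrene is presented, whereas C4 follows from the endo or exo orientation and is harmless as long as both diastereomers share the C2 sense. Regioselectivity (aryl on C2) rests on the benzylic, para-oxygen-stabilised positive charge in the transition state. Chemoselectivity for 7 over the prenyl alkenes rests on the para-silyloxy donor, which makes 7 the best π-nucleophile present and allows −40 °C, where protonation of a prenyl alkene next to the free phenol should be slow. The silyl ether on the second ortho oxygen permits only one quinone methide per molecule, and the sieves take up methanol so that it does not compete for the catalyst.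

Step 6
Reactants: 11 (2S,4S)-5-(tert-butyldimethylsilyloxy)-2-[4-(tert-butyldimethylsilyloxy)phenyl]-4,7-dimethoxy-6,8-bis(3-methylbut-2-enyl)chroman
Product: 12 (2S)-5-(tert-butyldimethylsilyloxy)-2-[4-(tert-butyldimethylsilyloxy)phenyl]-7-methoxy-6,8-bis(3-methylbut-2-enyl)chroman-4-ol (C4 epimers)
Conditions: PPTS (0.2 equiv), THF/H2O (4:1), 0 °C to rt
Reagents that add atoms: water, O
Why: Acid-catalysed solvolysis of an electron-rich benzylic methyl ether (unimolecular substitution); the C4 cation is stabilised by O1, the C5 oxygen and the C7 methoxy group, so a weak acid suffices, water in large excess captures it, and C2 and the aryl silyl ethers are not involved.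

Step 7
Reactants: 12 (2S)-5-(tert-butyldimethylsilyloxy)-2-[4-(tert-butyldimethylsilyloxy)phenyl]-7-methoxy-6,8-bis(3-methylbut-2-enyl)chroman-4-ol
Product: 13 (2S)-5-(tert-butyldimethylsilyloxy)-2-[4-(tert-butyldimethylsilyloxy)phenyl]-7-methoxy-6,8-bis(3-methylbut-2-enyl)chroman-4-one
Conditions: DMP (1.3 equiv), pyridine (3 equiv), CH2Cl2, 0 °C to rt
Reagents that add atoms: none
Why: Dess–Martin oxidation of a secondary benzylic alcohol; the reagent leaves isolated trisubstituted alkenes and silyl ethers alone, both C4 epimers converge on one ketone, and pyridine keeps the medium from ionising C4.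

Step 8
Reactants: 13 (2S)-5-(tert-butyldimethylsilyloxy)-2-[4-(tert-butyldimethylsilyloxy)phenyl]-7-methoxy-6,8-bis(3-methylbut-2-enyl)chroman-4-one
Product: 14 (2S)-5-hydroxy-2-(4-hydroxyphenyl)-7-methoxy-6,8-bis(3-methylbut-2-enyl)chroman-4-one
Conditions: TBAF (2.5 equiv), AcOH (2.5 equiv), THF, 0 °C
Reagents that add atoms: none
Why: Fluoride cleavage of two aryl silyl ethers; acetic acid protonates each phenoxide as it forms, so neither β-elimination of O1 nor the quinone methide path from the 4'-phenoxide can scramble C2, and the prenyl groups are inert.

## Compound list

1 | 2,4,6-trihydroxybenzaldehyde | O=Cc1c(O)cc(O)cc1O | starting material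
2 | prenyl bromide (1-bromo-3-methylbut-2-ene) | CC(C)=CCBr | starting material
3 | 2,4,6-trihydroxy-3,5-bis(3-methylbut-2-enyl)benzaldehyde | O=Cc1c(O)c(CC=C(C)C)c(O)c(CC=C(C)C)c1O | intermediate
4 | 2,6-dihydroxy-4-methoxy-3,5-bis(3-methylbut-2-enyl)benzaldehyde | O=Cc1c(O)c(CC=C(C)C)c(OC)c(CC=C(C)C)c1O | intermediate
5 | 2-(tert-butyldimethylsilyloxy)-6-hydroxy-4-methoxy-3,5-bis(3-methylbut-2-enyl)benzaldehyde | O=Cc1c(O)c(CC=C(C)C)c(OC)c(CC=C(C)C)c1O[Si](C)(C)C(C)(C)C | intermediate
6 | 4-(tert-butyldimethylsilyloxy)benzaldehyde | O=Cc1ccc(O[Si](C)(C)C(C)(C)C)cc1 | starting material
7 | tert-butyldimethyl(4-vinylphenoxy)silane | C=Cc1ccc(O[Si](C)(C)C(C)(C)C)cc1 | intermediate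
8 | trimethyl orthoformate | COC(OC)OC | starting material
9 | dimethyl acetal of 5 (not isolated) | COC(OC)c1c(O)c(CC=C(C)C)c(OC)c(CC=C(C)C)c1O[Si](C)(C)C(C)(C)C | intermediate
10 | 4-methoxy ortho-quinone methide from 9 (not isolated; exocyclic double-bond geometry not defined) | COC=C1C(=O)C(CC=C(C)C)=C(OC)C(CC=C(C)C)=C1O[Si](C)(C)C(C)(C)C | intermediate
11 | (2S,4S)-5-(tert-butyldimethylsilyloxy)-2-[4-(tert-butyldimethylsilyloxy)phenyl]-4,7-dimethoxy-6,8-bis(3-methylbut-2-enyl)chroman (2,4-cis drawn; the (2S,4R) epimer may accompany it) | CO[C@H]1C[C@@H](c2ccc(O[Si](C)(C)C(C)(C)C)cc2)Oc2c(CC=C(C)C)c(OC)c(CC=C(C)C)c(O[Si](C)(C)C(C)(C)C)c12 | intermediate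
12 | (2S)-5-(tert-butyldimethylsilyloxy)-2-[4-(tert-butyldimethylsilyloxy)phenyl]-7-methoxy-6,8-bis(3-methylbut-2-enyl)chroman-4-ol (C4 epimers) | OC1C[C@@H](c2ccc(O[Si](C)(C)C(C)(C)C)cc2)Oc2c(CC=C(C)C)c(OC)c(CC=C(C)C)c(O[Si](C)(C)C(C)(C)C)c12 | intermediate
13 | (2S)-5-(tert-butyldimethylsilyloxy)-2-[4-(tert-butyldimethylsilyloxy)phenyl]-7-methoxy-6,8-bis(3-methylbut-2-enyl)chroman-4-one | O=C1C[C@@H](c2ccc(O[Si](C)(C)C(C)(C)C)cc2)Oc2c(CC=C(C)C)c(OC)c(CC=C(C)C)c(O[Si](C)(C)C(C)(C)C)c12 | intermediate
14 | (2S)-5-hydroxy-2-(4-hydroxyphenyl)-7-methoxy-6,8-bis(3-methylbut-2-enyl)chroman-4-one | COc1c(CC=C(C)C)c(O)c2c(c1CC=C(C)C)O[C@H](c1ccc(O)cc1)CC2=O | target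

## Step count and least certain steps

Total: 8 steps. Longest linear sequence: 7 steps (steps 1, 2, 3, 5, 6, 7, 8 from 1); step 4 is a one-step side branch.

**Step 5 (key step, new method).** The most likely failure is insufficient discrimination between the two faces of the styrene in the O1–C2 closure. The first bond (C3–C4) forms away from C2, and the benzylic cation may rotate before the ring closes. Acid-induced cyclisation of a prenyl group onto the free phenol of 5 and cationic oligomerisation of 7 would lower conversion further. The fallback uses known chemistry and moves the stereochemical decision to a resolution. It sets out from 5 (with 7 and 8) and returns at 13. Sc(OTf)3 (5 mol%) in CH2Cl2 at 0 °C, the established achiral version of the reaction, should give the racemic chroman F1. Hydrolysis as in step 6 should give the racemic alcohol F2, and Dess–Martin oxidation as in step 7 the racemic flavanone F3. Kinetic resolution of F3 by asymmetric transfer hydrogenation follows (RuCl(p-cymene)[(R,R)-TsDPEN] or its antipode, whichever reduces the (2R)-ketone faster, HCO2H/Et3N, EtOAc, rt, run to a little over half conversion). It should convert the (2R)-enantiomer into the (2R,4R)-cis-alcohol F4 and leave the (2S)-ketone, which is 13. At most half of the material is carried on.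

**Step 1.** The most likely failure is poor control of the double alkylation: O-prenylation, and a further alkylation at an already prenylated carbon with loss of aromaticity, both expected from an ambident polyphenolate. The fallback builds the two C–C bonds by sigmatropic rearrangement instead. It sets out from 1 and returns at 4, so it also replaces step 2. Methylation of the para hydroxyl of 1 (Me2SO4, K2CO3, acetone) should give 2,6-dihydroxy-4-methoxybenzaldehyde F5. Etherification of both hydroxyls (methyl 2-methylbut-3-yn-2-yl carbonate, DBU, CuCl2 cat., MeCN, 0 °C) should give the bis(1,1-dimethylpropargyl) ether F6. Semihydrogenation (H2, Pd/CaCO3 poisoned with Pb(OAc)2, quinoline, EtOAc) should give the bis(1,1-dimethylallyl) ether F7. Heating (toluene, 110 °C) should bring about two aromatic Claisen rearrangements, each to the only free ortho carbon and each turning the 1,1-dimethylallyl group into a prenyl group, to give 4.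

**Step 2.** The most likely failure is over-methylation at a chelated ortho hydroxyl, or methylation on carbon of the ambident phenolate. The fallback avoids a free phenolate. It sets out from 3 and returns at 4: Mitsunobu etherification (MeOH, PPh3, DIAD, THF, 0 °C) selects the most acidic, non-chelated phenol by protonation of the betaine. This fallback makes no new compound (F0).

**Step 6.** The most likely failure is loss of a proton from C3 of the C4 cation, giving elimination to the 2H-chromene instead of capture by water, or slow ionisation of the C2–O1 bond now that ring B carries a donor. The fallback replaces solvolysis by oxidation. It sets out from 11 and returns at 13, so it also replaces step 7: DDQ (1.2 equiv) in CH2Cl2/pH 7 buffer at 0 °C abstracts the hydridic C4–H next to the methoxy group, and water collapses the oxocarbenium ion to the ketone. The benzylic CH2 groups of the prenyl chains are the sites to watch. This fallback makes no new compound (F0).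

## Further compounds

F1 | step 5 | racemic 5-(tert-butyldimethylsilyloxy)-2-[4-(tert-butyldimethylsilyloxy)phenyl]-4,7-dimethoxy-6,8-bis(3-methylbut-2-enyl)chroman (mixture of diastereomers) | COC1CC(c2ccc(O[Si](C)(C)C(C)(C)C)cc2)Oc2c(CC=C(C)C)c(OC)c(CC=C(C)C)c(O[Si](C)(C)C(C)(C)C)c12
F2 | step 5 | racemic 5-(tert-butyldimethylsilyloxy)-2-[4-(tert-butyldimethylsilyloxy)phenyl]-7-methoxy-6,8-bis(3-methylbut-2-enyl)chroman-4-ol (mixture of diastereomers) | OC1CC(c2ccc(O[Si](C)(C)C(C)(C)C)cc2)Oc2c(CC=C(C)C)c(OC)c(CC=C(C)C)c(O[Si](C)(C)C(C)(C)C)c12
F3 | step 5 | racemic 5-(tert-butyldimethylsilyloxy)-2-[4-(tert-butyldimethylsilyloxy)phenyl]-7-methoxy-6,8-bis(3-methylbut-2-enyl)chroman-4-one | O=C1CC(c2ccc(O[Si](C)(C)C(C)(C)C)cc2)Oc2c(CC=C(C)C)c(OC)c(CC=C(C)C)c(O[Si](C)(C)C(C)(C)C)c12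
F4 | step 5 | (2R,4R)-5-(tert-butyldimethylsilyloxy)-2-[4-(tert-butyldimethylsilyloxy)phenyl]-7-methoxy-6,8-bis(3-methylbut-2-enyl)chroman-4-ol | O[C@@H]1C[C@H](c2ccc(O[Si](C)(C)C(C)(C)C)cc2)Oc2c(CC=C(C)C)c(OC)c(CC=C(C)C)c(O[Si](C)(C)C(C)(C)C)c12
F5 | step 1 | 2,6-dihydroxy-4-methoxybenzaldehyde | O=Cc1c(O)cc(OC)cc1O
F6 | step 1 | 4-methoxy-2,6-bis(2-methylbut-3-yn-2-yloxy)benzaldehyde | O=Cc1c(OC(C)(C)C#C)cc(OC)cc1OC(C)(C)C#C
F7 | step 1 | 4-methoxy-2,6-bis(2-methylbut-3-en-2-yloxy)benzaldehyde | O=Cc1c(OC(C)(C)C=C)cc(OC)cc1OC(C)(C)C=C
F0 | step 2 | none | none
F0 | step 6 | none | none
A1 | alternative 1 | (2S)-2-(4-acetoxyphenyl)-5-hydroxy-7-methoxy-6,8-bis(3-methylbut-2-enyl)chroman-4-one | COc1c(CC=C(C)C)c(O)c2c(c1CC=C(C)C)O[C@H](c1ccc(OC(C)=O)cc1)CC2=O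
A2 | alternative 1 | (2S)-2-(4-acetoxyphenyl)-5-hydroxy-6,8-diiodo-7-methoxychroman-4-one | COc1c(I)c(O)c2c(c1I)O[C@H](c1ccc(OC(C)=O)cc1)CC2=O
A3 | alternative 1 | tributyl(3-methylbut-2-enyl)stannane | CCCC[Sn](CCCC)(CCCC)CC=C(C)C
A4 | alternative 1 | (2S)-naringenin, (2S)-5,7-dihydroxy-2-(4-hydroxyphenyl)chroman-4-one | O=C1C[C@@H](c2ccc(O)cc2)Oc2cc(O)cc(O)c12
A5 | alternative 2 | 3-methoxy-2,4-bis(3-methylbut-2-enyl)-5-(triisopropylsilyloxy)phenol | COc1c(CC=C(C)C)c(O)cc(O[Si](C(C)C)(C(C)C)C(C)C)c1CC=C(C)C
A6 | alternative 2 | 2-(3-methylbut-2-enyl)-3-(triisopropylsilyloxy)cyclobut-2-en-1-one | O=C1CC(O[Si](C(C)C)(C(C)C)C(C)C)=C1CC=C(C)C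
A7 | alternative 2 | 1-methoxy-5-methylhex-4-en-1-yne | COC#CCC=C(C)C
A8 | alternative 3 | (2S)-7-methoxy-5-(methoxymethoxy)-2-[4-(methoxymethoxy)phenyl]-6,8-bis(3-methylbut-2-enyl)chroman-4-one | COc1c(CC=C(C)C)c(OCOC)c2c(c1CC=C(C)C)O[C@H](c1ccc(OCOC)cc1)CC2=O
A9 | alternative 3 | 3-methoxy-5-(methoxymethoxy)-2,4-bis(3-methylbut-2-enyl)-6-(trimethylsilyl)phenyl trifluoromethanesulfonate | COc1c(CC=C(C)C)c(OCOC)c([Si](C)(C)C)c(OS(=O)(=O)C(F)(F)F)c1CC=C(C)C
A10 | alternative 3 | methyl (3S)-3-hydroxy-3-[4-(methoxymethoxy)phenyl]propanoate | O[C@H](c1ccc(OCOC)cc1)CC(=O)OC
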